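# Preacredinone A by a gold-catalysed furan-to-phenol ring synthesis: route proposal

**Numbering used throughout.** 1 2-methylfuran; 2 2,6-dimethoxybenzaldehyde; 3 5-lithio-2-methylfuran; 4 furyl aryl carbinol; 5 propargyl bromide; 6 furfuryl propargyl ether; 7 arene oxide; 8 phthalan phenol; 9 phthalan methyl ether; 10 benzhydryl chloride acetate; 11 alkoxysulfonium salt; 12 keto acetate; 13 aryl trifluoroacetate; 14 preacredinone A.

Atom labels: ring B is numbered C1 (aroyl), C2 (OH), C3 (H), C4 (Me), C5 (OMe), C6 (CH2OAc). C7 is the ketone carbon and C8 the benzylic CH2 carbon.

Remark on the chemistry: 1, 2 and 5 are taken as commercial. C7 is a stereocentre in 4, 6, 8, 9, 10 and 11, which are all handled as racemates; it is erased when C7 becomes the carbonyl carbon.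

## Analysis of the target

Preacredinone A (14) is a benzophenone in which ring A is a 2,6-dimethoxyphenyl group and ring B a pentasubstituted benzene, joined through the ketone carbon C7. Around ring B, C1 carries C7, C2 a free hydroxyl, C3 the only ring hydrogen, C4 a methyl group, C5 a methoxy group and C6 the acetoxymethyl group with its benzylic carbon C8. There is no stereocentre. The ketone has four ortho substituents and is strongly twisted, but no configurationally stable axis is expected, so the task is one of regiochemistry and oxidation level. The sensitive groups are the primary benzylic acetate (base-labile, and the free alcohol closes onto C7 as a lactol), the C2 phenol hydrogen-bonded to the ketone, and two electron-rich rings open to electrophiles and one-electron oxidants. The difficulty is to place five different substituents in a fixed order on ring B and to make a diaryl ketone whose ring A is oxygenated at both ortho positions, a pattern that electrophilic acylation of a meta-dimethoxyarene does not give. The plan rests on the fact that C7 and C8 sit on the neighbouring carbons C1 and C6: tied through one oxygen they form a 1-aryl-1,3-dihydroisobenzofuran, in which the future ketone and the future acetate are one cyclic ether. The benzene ring of that bicycle has oxygen on C5 next to the methyl-bearing C4, which is the pattern that a 5-methylfuran and an alkyne tethered through C7–O–C8 deliver when the furan is turned into a phenol.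

## Retrosynthetic reasoning

**14 to 12 (C2–O).** The C2 hydroxyl is removed first. In 12 the ketone has exactly one ortho C–H: ring A has none and C6 of ring B is substituted. A carbonyl-directed C–H oxygenation therefore has only one place to go. In the ring construction below C2 derives from a furan β-carbon, which would be awkward to oxygenate from the start, so the oxygen is added last. The forward reaction has to oxidise C2–H without harming the acetate or the methoxylated rings.

**12 to 10 to 9 (C7=O and C8–OAc from one ether).** The ketone is traced to the benzhydryl chloride 10 by a sulfoxide-mediated oxidation. Compound 10 is traced to the cyclic ether 9 by acylative cleavage of the C7–O bond. This cut is chosen because the very property that makes 9 delicate, easy ionisation at the doubly benzylic C7, decides the regiochemistry: the acyl group lands on the C8 oxygen and the leaving group on C7 in one operation. A direct hydride abstraction from 9 by a quinone oxidant was considered and set aside. C8–H2 is unhindered and ortho to the C5 oxygen, whereas C7–H lies in the plane of ring A between two methoxy groups, so oxidation at the wrong carbon (towards a lactone) could not be excluded.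

**9 to 8 (O–CH3).** The C5 methyl ether is cut back to the phenol. The phenol has to be capped before any acylating or oxidising reagent is used, and methyl is the group the target needs.

**8 to 6 (C1–C6 and C4–C5; key disconnection).** Ring B is opened at C1–C6 and C4–C5, and the C5 oxygen is returned to C4 as a furan oxygen. This gives the furfuryl propargyl ether 6. The cut is made here because both new bonds and the oxygen transfer occur in one catalytic isomerisation with no change in formula. The three-atom tether C7–O–C8 allows only one orientation of the alkyne, so the hydroxyl must appear on C5, beside the methyl-bearing C4 and ortho to the ring fusion. Two rings are gained in one step from a precursor that needs only two bond-forming steps.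

**6 to 4 + 5 (O–C8).** The ether is cut at the propargylic C–O bond, which is the bond a Williamson alkylation forms. The reverse polarity (ionising C7 and adding the propargylic alcohol) would invite the cation chemistry that the route tries to avoid.

**4 to 1 + 2 via 3 (C1–C7).** The carbinol is cut between the furan and C7. Aldehyde 2 already carries the 2,6-dimethoxy pattern, and 1 is lithiated cleanly at its free α-position to give 3. The 1,2-addition sets C7 at the alcohol level needed for the tether.

## Alternatives that were turned down

**Alternative 1: oxidative cleavage of an anthraquinone.** Here both C7 and C8 are the carbonyl carbons of the anthraquinone A2 (4-benzyloxy-5-methoxy-2-methyl-9,10-dioxoanthracen-1-yl methanesulfonate). The bond between ring A and the future C8 is cut oxidatively. In the forward step a strongly electrophilic peracid adds to the quinone carbonyl that has only one peri substituent, and ring A migrates to oxygen. This gives the seven-membered lactone A1, in which the new aryl–oxygen bond is the second ring A oxygen.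

- For it: the logic follows the way such benzophenones arise in nature. All ring B substituents, including the C2 oxygen as a benzyl ether, are in place before the key step. Anthraquinones are crystalline and reachable by classical annulations.
- Against it: quinone carbonyls are poor Baeyer–Villiger substrates and need a forcing oxidant that also attacks electron-rich rings. Four lactones are conceivable (two carbonyls, two migrating groups each), and the choice rests on small electronic and steric differences. After A1 the lactone must be opened, the ring A phenol methylated, the carboxyl carbon reduced to C8H2OH beside a diaryl ketone, the sulfonate exchanged for a methyl ether and the benzyl group removed. That is at least six steps after the key step, in addition to the synthesis of A2.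
- Comparison: on the C2 oxygen this alternative is stronger, since it needs no late C–H oxidation. The chosen route offers in exchange a shorter sequence, a regiochemistry fixed by a tether and a C8 that is at the right oxidation level from the start.

**Alternative 2: three-component ortho-acylation with ipso vinylation.** The C1–C7 bond and a C6–vinyl bond are cut. The components are the aryl iodide A4 (1-iodo-2-methoxy-3-methylbenzene), the acid chloride A5 (2,6-dimethoxybenzoyl chloride) and the acrylate A6 (methyl acrylate). In the forward step palladium inserts into the C–I bond, a strained bicyclic olefin relays it to the free ortho C–H, the palladacycle is acylated by A5, the olefin is extruded and a Heck reaction with A6 ends the sequence at the cinnamate A3.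

- For it: all three components are simple, and the methoxy group of A4 provides the ortho substituent this manifold needs. On paper it is the shortest plan: A3 would need oxidative cleavage of the alkene, selective reduction of the resulting aldehyde, acetylation and C2 hydroxylation.
- Against it: the acyl partner is di-ortho-substituted, and its oxidative addition to the palladacycle and the following C–C reductive elimination are the doubtful events. Two carbons of A6 are introduced only to be cut away again, in the presence of electron-rich arenes. The C2 hydroxyl still needs the same late directed oxidation, so the weakest point of the chosen route is not avoided.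
- Comparison: this alternative is stronger in step count and convergence. The chosen route offers a ring-forming step with close precedent on the same substrate class, no degradative steps and no aldehyde/ketone differentiation.

**Alternative 3: formal (3+3) ring synthesis on a furanone.** Ring B is cut at C3–C4 and C1–C6. The 1,3-bis(silyl enol ether) A8 supplies C1 to C3 with the aroyl group, and the furanone A9 (4-methoxy-5-methylfuran-3(2H)-one) supplies C4 to C6 and C8. In the forward step, under a titanium tetrahalide Lewis acid, the terminal carbon of A8 adds to the methyl-bearing β-carbon of A9 and opens the furanone. The central carbon then closes on the ketone and water is lost, giving the deacetyl compound A7, which needs only acetylation of the primary alcohol.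

- For it: it is the most convergent plan. All six ring B substituents, the free C2 hydroxyl included, would appear in one step, and no C–H oxidation is needed.
- Against it: the terminal carbon of such dienes normally attacks the most electrophilic site, which in A9 is the ketone and not the fully substituted β-carbon deactivated by the neighbouring methoxy donor. The reverse orientation would exchange the methyl and hydroxymethyl positions. The central carbon carries the bulky aroyl group. The Lewis acid can chelate and demethylate ring A. A ring-opening cyclisation of this furanone type is without close precedent, and A9 itself has to be made.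
- Comparison: this alternative is stronger in convergence and in the C2 oxygen. The chosen route offers a regiochemistry fixed by the tether and a known reaction class at the key step.

Key step: step 3

## Route

Step 1
Reactants: 1 2-methylfuran; 2 2,6-dimethoxybenzaldehyde
Product: 4 (2,6-dimethoxyphenyl)(5-methylfuran-2-yl)methanol (racemic), via 5-lithio-2-methylfuran 3 (not isolated)
Conditions: 1, n-BuLi, THF, −78 to 0 °C; then 2, −78 °C to rt; H2O
Reagents that add atoms: none
Why: α-Lithiation of the furan at its only free α-position followed by 1,2-addition of the heteroaryllithium to the non-enolisable aldehyde; the new stereocentre C7 is formed racemic and is removed later, and the acid-sensitive carbinol should be worked up without acid and purified on base-washed silica.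

Step 2
Reactants: 4 (2,6-dimethoxyphenyl)(5-methylfuran-2-yl)methanol; 5 propargyl bromide (3-bromoprop-1-yne)
Product: 6 2-[(2,6-dimethoxyphenyl)(prop-2-yn-1-yloxy)methyl]-5-methylfuran (racemic)
Conditions: NaH, THF–DMF, 0 °C; then 5, n-Bu4NI (cat.), 0 °C to rt
Reagents that add atoms: none
Why: Williamson ether synthesis; the hindered secondary alkoxide meets a small, reactive primary propargylic halide, and basic conditions keep the C7–O bond from ionising.

Step 3
Reactants: 6 2-[(2,6-dimethoxyphenyl)(prop-2-yn-1-yloxy)methyl]-5-methylfuran
Product: 8 1-(2,6-dimethoxyphenyl)-5-methyl-1,3-dihydroisobenzofuran-4-ol (racemic), via arene oxide 7 (not isolated)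
Conditions: (Ph3P)AuNTf2 (3 mol %), CH2Cl2, 0 °C to rt
Reagents that add atoms: none
Why: The cationic monovalent gold complex binds the terminal alkyne, and the furan adds through its C1=C2 bond to the internal alkyne carbon C6 in a 5-exo-dig sense, which forms C1–C6, closes the dihydrofuran ring and leaves a cyclopropyl gold carbenoid. This opens to a dienone gold carbene (C4=O, carbene on C5); the carbonyl oxygen adds to C5 to give an oxepine, and its disrotatory 6π electrocyclisation forms C4–C5 and closes ring B as arene oxide 7. Opening of 7 at the C4–O bond gives a methyl-substituted pentadienyl cation, and loss of the C5 proton leaves the hydroxyl on C5. The closest known reaction is the gold-catalysed furan–yne phenol synthesis of furfuryl propargyl ethers and N-propargyl furfurylamines, which gives 4-hydroxy-1,3-dihydroisobenzofurans and 4-hydroxyisoindolines. No stereocentre is created; C7 is untouched. The regiochemistry needs no control beyond the three-atom tether C7–O–C8, which allows only exo attack at C6 and so puts the hydroxyl ortho to the ring fusion and next to the methyl-bearing carbon. The chemoselectivity needed is alkyne activation in preference to heterolysis of the doubly activated C7–O bond, which a soft, non-protic π-acid at low loading and low temperature in a non-nucleophilic solvent should secure.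

Step 4
Reactants: 8 1-(2,6-dimethoxyphenyl)-5-methyl-1,3-dihydroisobenzofuran-4-ol
Product: 9 1-(2,6-dimethoxyphenyl)-4-methoxy-5-methyl-1,3-dihydroisobenzofuran (racemic)
Conditions: MeI, K2CO3, DMF, rt
Reagents that add atoms: iodomethane, SMILES CI
Why: Williamson O-methylation of a phenol; the phenoxide is flanked by two ortho groups but methyl iodide is small, and the basic medium does not disturb the benzhydryl ether.

Step 5
Reactants: 9 1-(2,6-dimethoxyphenyl)-4-methoxy-5-methyl-1,3-dihydroisobenzofuran
Product: 10 [6-[chloro(2,6-dimethoxyphenyl)methyl]-2-methoxy-3-methylphenyl]methyl acetate (racemic)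
Conditions: AcCl, ZnCl2 (5 mol %), CH2Cl2, −20 to 0 °C; then 2,6-lutidine (cat.), concentrate; used crude
Reagents that add atoms: acetyl chloride, SMILES CC(Cl)=O
Why: Acylative cleavage of an ether by an acyl chloride under Lewis acid catalysis; O-acetylation of the ring oxygen gives an acyloxonium ion that ionises at C7, where both aryl rings stabilise the cation, and not at the primary benzylic C8, and chloride then caps C7. The acetate thus arrives on the C8 oxygen and the leaving group on C7 in one step; the amine is added before concentration so that the zinc salt cannot reverse the opening, and the moisture-sensitive chloride is carried on without purification.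

Step 6
Reactants: 10 [6-[chloro(2,6-dimethoxyphenyl)methyl]-2-methoxy-3-methylphenyl]methyl acetate
Product: 12 [6-(2,6-dimethoxybenzoyl)-2-methoxy-3-methylphenyl]methyl acetate, via alkoxysulfonium chloride 11 (not isolated)
Conditions: DMSO, NaHCO3, rt to 60 °C
Reagents that add atoms: dimethyl sulfoxide, SMILES CS(C)=O
Why: Kornblum oxidation; the benzhydryl chloride ionises in DMSO and is captured at oxygen as alkoxysulfonium salt 11, hydrogen carbonate forms the sulfur ylide, and this removes the C7 hydrogen through a five-membered transition state with release of dimethyl sulfide. There is no β-hydrogen, so elimination cannot compete, and the intramolecular hydrogen transfer is not hindered by the two ortho methoxy groups that shield C7–H from external oxidants.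

Step 7
Reactants: 12 [6-(2,6-dimethoxybenzoyl)-2-methoxy-3-methylphenyl]methyl acetate
Product: 14 preacredinone A, [2-(2,6-dimethoxybenzoyl)-3-hydroxy-6-methoxy-5-methylphenyl]methyl acetate, via aryl trifluoroacetate 13 (not isolated)
Conditions: Pd(OAc)2 (10 mol %), PhI(OCOCF3)2, ClCH2CH2Cl, 60–80 °C; then pH 7 phosphate buffer, rt
Reagents that add atoms: [bis(trifluoroacetoxy)iodo]benzene, SMILES O=C(O[I](OC(=O)C(F)(F)F)c1ccccc1)C(F)(F)F
Why: Ketone-directed ortho C–H hydroxylation; the carbonyl oxygen directs cyclopalladation by divalent palladium at C2 (five-membered palladacycle), the trivalent iodine reagent oxidises this to a tetravalent palladium aryl trifluoroacetate, and C–O reductive elimination gives 13, which is hydrolysed on work-up. C2 is the only ortho C–H of the benzophenone and lies para to the C5 methoxy group, and the phenol is protected as its trifluoroacetate while the oxidant is present.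

## Compound list

1 | 2-methylfuran | Cc1ccco1 | starting material
2 | 2,6-dimethoxybenzaldehyde | COc1cccc(OC)c1C=O | starting material
3 | 5-lithio-2-methylfuran | [Li]c1ccc(C)o1 | intermediate
4 | (2,6-dimethoxyphenyl)(5-methylfuran-2-yl)methanol (racemic) | COc1cccc(OC)c1C(O)c1ccc(C)o1 | intermediate
5 | propargyl bromide (3-bromoprop-1-yne) | C#CCBr | starting material
6 | 2-[(2,6-dimethoxyphenyl)(prop-2-yn-1-yloxy)methyl]-5-methylfuran (racemic) | COc1cccc(OC)c1C(OCC#C)c1ccc(C)o1 | intermediate
7 | 4,5-epoxy-1-(2,6-dimethoxyphenyl)-5-methyl-1,3,4,5-tetrahydroisobenzofuran (arene oxide of 8, in equilibrium with its oxepine valence tautomer; racemic, diastereomer mixture) | COc1cccc(OC)c1C1OCC2=C1C=CC3(C)OC23 | intermediate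
8 | 1-(2,6-dimethoxyphenyl)-5-methyl-1,3-dihydroisobenzofuran-4-ol (racemic) | COc1cccc(OC)c1C1OCc2c(O)c(C)ccc12 | intermediate
9 | 1-(2,6-dimethoxyphenyl)-4-methoxy-5-methyl-1,3-dihydroisobenzofuran (racemic) | COc1cccc(OC)c1C1OCc2c(OC)c(C)ccc12 | intermediate
10 | [6-[chloro(2,6-dimethoxyphenyl)methyl]-2-methoxy-3-methylphenyl]methyl acetate (racemic) | COc1cccc(OC)c1C(Cl)c1ccc(C)c(OC)c1COC(C)=O | intermediate
11 | {[2-(acetoxymethyl)-3-methoxy-4-methylphenyl](2,6-dimethoxyphenyl)methoxy}dimethylsulfonium chloride (racemic) | C[S+](C)OC(c1c(OC)cccc1OC)c1ccc(C)c(OC)c1COC(C)=O.[Cl-] | intermediate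
12 | [6-(2,6-dimethoxybenzoyl)-2-methoxy-3-methylphenyl]methyl acetate | COc1cccc(OC)c1C(=O)c1ccc(C)c(OC)c1COC(C)=O | intermediate
13 | [2-(2,6-dimethoxybenzoyl)-6-methoxy-5-methyl-3-(trifluoroacetoxy)phenyl]methyl acetate | COc1cccc(OC)c1C(=O)c1c(OC(=O)C(F)(F)F)cc(C)c(OC)c1COC(C)=O | intermediate
14 | preacredinone A, [2-(2,6-dimethoxybenzoyl)-3-hydroxy-6-methoxy-5-methylphenyl]methyl acetate | COc1cccc(OC)c1C(=O)c1c(O)cc(C)c(OC)c1COC(C)=O | target

## Step count and least certain steps

Total step count: 7. Longest linear sequence: 7 steps (1 to 14; the route is linear).

**Step 3 (key step).** The most likely failure is heterolysis of the C7–O bond before the alkyne reacts. Traces of acid from the catalyst, or the gold centre itself, can ionise the ether to a furyl(aryl)methyl cation stabilised by the furan and by ring A. This would lead to loss of the propargyloxy group and oligomerisation.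

The fallback switches off the donor ability of ring A with two temporary bromine atoms. It sets out from 2 and returns at 8.
- Bromination of 2 (Br2, NaOAc, AcOH) should give 3,5-dibromo-2,6-dimethoxybenzaldehyde F1.
- Addition of 3 (THF, −78 °C) should give (3,5-dibromo-2,6-dimethoxyphenyl)(5-methylfuran-2-yl)methanol F2.
- NaH and 5 should give 2-[(3,5-dibromo-2,6-dimethoxyphenyl)(prop-2-yn-1-yloxy)methyl]-5-methylfuran F3.
- (Ph3P)AuNTf2 in CH2Cl2 should then give 1-(3,5-dibromo-2,6-dimethoxyphenyl)-5-methyl-1,3-dihydroisobenzofuran-4-ol F4.
- Halogen–lithium exchange on F4 (excess n-BuLi, THF, −78 °C; MeOH) removes both bromines and gives 8.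

The bromines are meta to C7 and withdraw inductively. They also force both methoxy groups out of the ring plane, so the cation at C7 loses most of its stabilisation while the furan and the alkyne are unchanged.

**Step 7.** Cyclopalladation may be slow because the tetra-ortho-substituted ketone cannot easily lie in the plane of ring B. The trivalent iodine oxidant may attack the methoxylated rings, and the trifluoroacetic acid released may exchange the benzylic acetate.

The fallback introduces the C2 oxygen through a halogen placed by the phenol. It sets out from 8 and returns at 14.
- I2 and NaHCO3 in aqueous THF iodinate the phenoxide at its only free para position, C2, and leave the non-phenolic ring A alone. This gives 1-(2,6-dimethoxyphenyl)-7-iodo-5-methyl-1,3-dihydroisobenzofuran-4-ol F5.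
- MeI and K2CO3 give 1-(2,6-dimethoxyphenyl)-7-iodo-4-methoxy-5-methyl-1,3-dihydroisobenzofuran F6.
- AcCl with catalytic ZnCl2 gives [6-[chloro(2,6-dimethoxyphenyl)methyl]-5-iodo-2-methoxy-3-methylphenyl]methyl acetate F7.
- DMSO and NaHCO3 give [6-(2,6-dimethoxybenzoyl)-5-iodo-2-methoxy-3-methylphenyl]methyl acetate F8.
- Miyaura borylation (bis(pinacolato)diboron, PdCl2(dppf), KOAc, dioxane, 80 °C; zerovalent palladium cycle) gives [6-(2,6-dimethoxybenzoyl)-2-methoxy-3-methyl-5-(4,4,5,5-tetramethyl-1,3,2-dioxaborolan-2-yl)phenyl]methyl acetate F9.
- Oxidation of the C–B bond with NaBO3·4H2O in THF–H2O at rt gives 14.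

**Step 5.** The ring opening may be accompanied by Friedel–Crafts C-acetylation of ring A. The C7 cation may alkylate a second molecule. Chloride and acetate may scramble through participation of the neighbouring acetoxy group. The opening may also reverse when the acyl chloride is removed.

The fallback replaces acylative ionisation by reductive ring opening. It sets out from 9 and returns at 12.
- Ionic hydrogenation (Et3SiH, CF3CO2H, CH2Cl2, 0 °C; then K2CO3, MeOH) cleaves the C7–O bond and gives [6-(2,6-dimethoxybenzyl)-2-methoxy-3-methylphenyl]methanol F10.
- Ac2O and pyridine give [6-(2,6-dimethoxybenzyl)-2-methoxy-3-methylphenyl]methyl acetate F11.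
- DDQ in CH2Cl2–H2O oxidises the diarylmethane carbon C7 to the ketone 12. In F11 the competing C8 position is deactivated as its acetate, and C7 carries two hydrogens, one of which can align with ring A.

**Step 6.** The alkoxysulfonium ion 11 may revert to the cation and be trapped by adventitious water, chloride may demethylate it at sulfur, or the acetyl group may migrate to the C7 oxygen. In each case the oxidation would be incomplete.

The fallback separates substitution and oxidation. It sets out from 10 and returns at 12.
- Buffered hydrolysis (NaHCO3, acetone–H2O, 0 °C) gives [6-[(2,6-dimethoxyphenyl)(hydroxy)methyl]-2-methoxy-3-methylphenyl]methyl acetate F12.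
- MnO2 in CH2Cl2 oxidises the benzhydrol to 12.

## Further compounds

F1 | step 3 | 3,5-dibromo-2,6-dimethoxybenzaldehyde | COc1c(Br)cc(Br)c(OC)c1C=O
F2 | step 3 | (3,5-dibromo-2,6-dimethoxyphenyl)(5-methylfuran-2-yl)methanol (racemic) | COc1c(Br)cc(Br)c(OC)c1C(O)c1ccc(C)o1
F3 | step 3 | 2-[(3,5-dibromo-2,6-dimethoxyphenyl)(prop-2-yn-1-yloxy)methyl]-5-methylfuran (racemic) | COc1c(Br)cc(Br)c(OC)c1C(OCC#C)c1ccc(C)o1
F4 | step 3 | 1-(3,5-dibromo-2,6-dimethoxyphenyl)-5-methyl-1,3-dihydroisobenzofuran-4-ol (racemic) | COc1c(Br)cc(Br)c(OC)c1C1OCc2c(O)c(C)ccc12
F5 | step 7 | 1-(2,6-dimethoxyphenyl)-7-iodo-5-methyl-1,3-dihydroisobenzofuran-4-ol (racemic) | COc1cccc(OC)c1C1OCc2c(O)c(C)cc(I)c12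
F6 | step 7 | 1-(2,6-dimethoxyphenyl)-7-iodo-4-methoxy-5-methyl-1,3-dihydroisobenzofuran (racemic) | COc1cccc(OC)c1C1OCc2c(OC)c(C)cc(I)c12
F7 | step 7 | [6-[chloro(2,6-dimethoxyphenyl)methyl]-5-iodo-2-methoxy-3-methylphenyl]methyl acetate (racemic) | COc1cccc(OC)c1C(Cl)c1c(I)cc(C)c(OC)c1COC(C)=O
F8 | step 7 | [6-(2,6-dimethoxybenzoyl)-5-iodo-2-methoxy-3-methylphenyl]methyl acetate | COc1cccc(OC)c1C(=O)c1c(I)cc(C)c(OC)c1COC(C)=O
F9 | step 7 | [6-(2,6-dimethoxybenzoyl)-2-methoxy-3-methyl-5-(4,4,5,5-tetramethyl-1,3,2-dioxaborolan-2-yl)phenyl]methyl acetate | COc1cccc(OC)c1C(=O)c1c(B2OC(C)(C)C(C)(C)O2)cc(C)c(OC)c1COC(C)=O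
F10 | step 5 | [6-(2,6-dimethoxybenzyl)-2-methoxy-3-methylphenyl]methanol | COc1cccc(OC)c1Cc1ccc(C)c(OC)c1CO
F11 | step 5 | [6-(2,6-dimethoxybenzyl)-2-methoxy-3-methylphenyl]methyl acetate | COc1cccc(OC)c1Cc1ccc(C)c(OC)c1COC(C)=O
F12 | step 6 | [6-[(2,6-dimethoxyphenyl)(hydroxy)methyl]-2-methoxy-3-methylphenyl]methyl acetate (racemic) | COc1cccc(OC)c1C(O)c1ccc(C)c(OC)c1COC(C)=O
A1 | alternative 1 | 10-(benzyloxy)-1-methoxy-8-methyl-7-(methylsulfonyloxy)dibenzo[b,e]oxepine-6,11-dione | COc1cccc2OC(=O)c3c(OS(C)(=O)=O)c(C)cc(OCc4ccccc4)c3C(=O)c12
A2 | alternative 1 | 4-(benzyloxy)-5-methoxy-2-methyl-9,10-dioxo-9,10-dihydroanthracen-1-yl methanesulfonate | COc1cccc2C(=O)c3c(OS(C)(=O)=O)c(C)cc(OCc4ccccc4)c3C(=O)c12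
A3 | alternative 2 | methyl (E)-3-[6-(2,6-dimethoxybenzoyl)-2-methoxy-3-methylphenyl]prop-2-enoate | COC(=O)/C=C/c1c(OC)c(C)ccc1C(=O)c1c(OC)cccc1OC
A4 | alternative 2 | 1-iodo-2-methoxy-3-methylbenzene | COc1c(C)cccc1I
A5 | alternative 2 | 2,6-dimethoxybenzoyl chloride | COc1cccc(OC)c1C(Cl)=O
A6 | alternative 2 | methyl acrylate | C=CC(=O)OC
A7 | alternative 3 | (2,6-dimethoxyphenyl)[6-hydroxy-2-(hydroxymethyl)-3-methoxy-4-methylphenyl]methanone | COc1cccc(OC)c1C(=O)c1c(O)cc(C)c(OC)c1CO
A8 | alternative 3 | 1-(2,6-dimethoxyphenyl)-1,3-bis(trimethylsilyloxy)buta-1,3-diene | COc1cccc(OC)c1C(O[Si](C)(C)C)=CC(=C)O[Si](C)(C)C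
A9 | alternative 3 | 4-methoxy-5-methylfuran-3(2H)-one | COC1=C(C)OCC1=O
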